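Remark on numbering: isoflavone locants are used throughout (ring A with C5–C8, ring C with O1–C4, ring B with C1'–C6', side chain C1''–C4''). In the chalcone the carbon that becomes C2 is called Cβ and the one that becomes C3 is called Cα.

## Analysis of the target

Vogelin E (14) is an isoflavone, a chromen-4-one (rings A and C) that carries aryl ring B on C3. Ring A has the phloroglucinol pattern with hydroxyls at C5 and C7. Ring B has a hydroxyl at C4' and, ortho to it at C3', an (E)-4-hydroxy-3-methylbut-2-enyl chain. There is no stereocenter; the only stereochemical element is the trisubstituted C2''=C3'' double bond, whose hydroxymethyl group must lie trans to the benzylic C1''. The sensitive groups are three phenols (the one at C5 chelated to C4=O), a pyranone whose C2 is open to hard nucleophiles, and an allylic alcohol ortho to a free phenol, which ionises or cyclises under acid; its olefin also excludes hydrogenolysis and strong oxidants late in the route. The difficulty lies in the ordering: the aryl group must end on C3 and not C2, the C5 chain must reach C3' with defined geometry, and the phenol protection must come off without harm to olefin or allylic alcohol. The strategy rests on two facts. O4' is para to C1', so ring B is an electron-rich, willing migrating group. The C2–C3(C1')–C4 segment of ring C is the Cβ–Cα–C=O segment of a chalcone whose aryl group has moved from Cβ to Cα. Because a chalcone comes from one aldol condensation of two simple aromatic building blocks, the oxidative 1,2-aryl shift with closure of ring C is the only step of real risk.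

## Retrosynthetic reasoning

**14 from 13.** No skeletal bond is cut; the C4'' alcohol is traced back to the aldehyde 13. An enal is what a cross-metathesis delivers directly, and its conjugation holds the E geometry. The forward step must reduce the aldehyde 1,2 and spare the olefin and the chromone carbonyl.

**13 from 11 and 12.** The C2''=C3'' double bond is cut. This divides the chain into an allyl group on ring B and the commercial four-carbon aldehyde 12, and the geometry is set in the same step that joins them. Cutting C3'–C1'' or C1''–C2'' instead would need a geometrically pure C5 or C4 organometallic partner made separately. The forward metathesis must be E-selective and tolerate three free phenols.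

**11 from 10.** The three phenols are masked as benzyl ethers in 10. They are removed at this point, after the last palladium step and before the allylic alcohol exists. A Lewis-acid cleavage tolerates a terminal olefin but not an ionisable allylic alcohol, and hydrogenolysis is excluded once any olefin is present.

**10 from 8 and 9.** The C3'–C1'' bond is cut, leaving bromine on C3' of 8 and the allyl group on stannane 9. The allyl group cannot be carried further back, because the oxidant of the ring-forming step attacks isolated olefins; bromine is inert to it and to everything before it. The forward step is a Stille coupling at an aryl bromide ortho to an ether.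

**8 from 6 (through 7).** O1–C2 and C3–C1' are cut and C1' is reattached to the carbon that becomes C2. This turns the isoflavone into the 2'-hydroxychalcone 6. What is gained is ring C with the aryl group unambiguously on C3, from a compound that one condensation provides. The forward step must move ring B, and only ring B, from Cβ to Cα, leave Cβ at the aldehyde oxidation level as acetal 7, and then let the 2'-hydroxyl close the ring.

**6 from 3 and 5.** The Cα=Cβ bond is cut (aldol condensation). Ketone 3 supplies ring A with its free ortho hydroxyl for the later ring closure. Aldehyde 5 supplies ring B with the benzyl ether para and the bromine meta to the future migrating carbon.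

**3 from 1 and 2; 5 from 4 and 2.** O-benzyl bonds are cut. Ketone 1 needs two of its three hydroxyls protected, and the one hydrogen-bonded to the carbonyl stays free by itself. Aldehyde 4 already has the bromine in the right place.

## Alternatives that were turned down

**Alternative 1:** Ring C is cut at C3–C4 and O1–C8a. Ring A comes from 2,4,6-trifluorobenzoyl chloride (A2), and ring B with the complete silylated side chain comes from the arylacetaldehyde A3, used as an enamine.
- Forward key step: the enamine β-carbon is acylated by A2, aqueous K2CO3 hydrolyses the enaminone, and the enolate oxygen displaces an ortho fluoride by SNAr to give the 5,7-difluoroisoflavone A1.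
- For it: it is convergent, uses no heavy-metal oxidant, and has the side chain in place before the ring is made, so no late C–C bond is needed. On these points it is stronger than the chosen route.
- Against it: the two fluorides of A1 must still be exchanged for oxygen by two further SNAr reactions with an alkoxide. After the first exchange the new donor deactivates the ring toward the second. The pyranone C2 of A1 competes for the same nucleophile, with ring opening.
- Against it, continued: A3 is an enolisable, homobenzylic aldehyde with a silyl ether on a phenol that aqueous carbonate may remove, and it needs several steps of its own.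
- Comparison: the chosen route has all three oxygens in place from the first step and confines the uncertainty to one well-known transformation.

**Alternative 2:** Ring C is cut at C3–C4 and O1–C2, giving the salicylaldehyde A5 and the aryl(trimethylsilyl)alkyne A6.
- Forward key step: [Cp*RhCl2]2 (Cp* is pentamethylcyclopentadienyl) with Cu(OAc)2 as oxidant cleaves the formyl C–H bond of A5 at trivalent rhodium, the alkyne inserts into the acyl–rhodium bond, and C–O bond formation closes the ring. The product is the 2-silylisoflavone A4, with silicon meant to steer the aryl group to C3.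
- For it: it is the most convergent plan, with one catalytic step joining two fully oxygenated halves. In bond economy it is stronger than the chosen route.
- Against it: aryl groups normally prefer the alkyne carbon bound to rhodium, which leads to the 2-aryl (flavone) pattern, so silicon must override that preference. The acyl–rhodium species of A5 is flanked by two ortho oxygen substituents. Acetate can desilylate A6 before insertion.
- Against it, continued: A4 needs a separate C2–Si cleavage. The methoxymethyl ethers must then be removed with acid when the allylic alcohol ortho to a phenol is already present. A6 also needs several steps.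
- Comparison: in the chosen route the regiochemistry follows from the migratory aptitude of ring B, and all deprotection is finished before the allylic alcohol is made.

**Alternative 3:** The side chain is cut at C1''–C2'' and at C3''–CH3. The parts are the benzylic chloride A9, propargyl alcohol (A8) and a methyl group from Al(CH3)3.
- Forward key step: Cp2ZrCl2-catalysed syn-methylalumination of A8 gives the (E)-alkenylalane A10. Pd(PPh3)4-catalysed coupling with A9 in the same pot gives the tris(methoxymethyl) ether A7 of the target.
- For it: the geometry is fixed by a syn carbometalation and kept in the coupling. This is more rigorous than a thermodynamically controlled metathesis, and on this point it is stronger than the chosen route.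
- Against it: it only addresses the side chain. The isoflavone A9 with a chloromethyl group at C3' must still be built by some ring synthesis and carried through it. That chloride, ortho to an acetal oxygen, ionises easily.
- Against it, continued: excess Al(CH3)3 is a Lewis acid and a methyl donor toward the chromone carbonyl and the peri methoxymethyl ether. A7 must be deprotected with acid in the presence of the allylic alcohol.
- Comparison: the chosen route keeps the same late-stage logic of a handle at C3', but uses bromine, which is inert through the ring construction. It gets its E geometry from the strong thermodynamic preference of a conjugated enal and removes the protecting groups before the sensitive alcohol exists.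

Key step: step 4

## Route

**Step 1**
Reactants: 1 2,4,6-trihydroxyacetophenone; 2 benzyl bromide
Product: 3 1-[2,4-bis(benzyloxy)-6-hydroxyphenyl]ethanone
Conditions: BnBr (2.1 equiv), K2CO3 (2.2 equiv), DMF, 0 °C to rt
Reagents that add atoms: benzyl bromide, BrCc1ccccc1
Why: Williamson ether synthesis; the hydroxyl para to the acetyl group and one ortho hydroxyl are alkylated, while the remaining ortho hydroxyl is held in a hydrogen bond to the carbonyl and reacts much more slowly, so two equivalents of halide should stop at the bis-ether; low temperature and carbonate in DMF keep C-benzylation of the nucleus down.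

**Step 2**
Reactants: 4 3-bromo-4-hydroxybenzaldehyde; 2 benzyl bromide
Product: 5 4-(benzyloxy)-3-bromobenzaldehyde
Conditions: BnBr (1.1 equiv), K2CO3, DMF, rt
Reagents that add atoms: benzyl bromide, BrCc1ccccc1
Why: Williamson ether synthesis on an acidic phenol (para formyl, ortho bromine); the aldehyde is not enolisable and is inert to carbonate.

**Step 3**
Reactants: 3 1-[2,4-bis(benzyloxy)-6-hydroxyphenyl]ethanone; 5 4-(benzyloxy)-3-bromobenzaldehyde
Product: 6 (E)-1-[2,4-bis(benzyloxy)-6-hydroxyphenyl]-3-[4-(benzyloxy)-3-bromophenyl]prop-2-en-1-one
Conditions: KOH (50% aq), EtOH–THF, rt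
Reagents that add atoms: none
Why: Claisen–Schmidt condensation; the methyl ketone enolate adds to the non-enolisable aldehyde and E1cB loss of water gives the conjugated E-enone, which as its phenoxide under strong base should stay open rather than close to the flavanone.

**Step 4**
Reactants: 6 (E)-1-[2,4-bis(benzyloxy)-6-hydroxyphenyl]-3-[4-(benzyloxy)-3-bromophenyl]prop-2-en-1-one
Product: 8 5,7-bis(benzyloxy)-3-[4-(benzyloxy)-3-bromophenyl]chromen-4-one, via β-keto dimethyl acetal 7 (not isolated)
Conditions: Tl(NO3)3·3H2O (1.2 equiv), MeOH–HC(OMe)3–CH2Cl2, rt; then 10% aq HCl, 50 °C; TlCl filtered off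
Reagents that add atoms: methanol, CO (its two methoxy groups are carried by 7 only and leave again on ring closure; no reagent atom remains in 8)
Why: Tl(NO3)3 attacks the Cα=Cβ bond of 6 as an electrophile, methanol opens the thallonium ion at the benzylic Cβ, where the para-benzyloxy ring stabilises positive charge, and a C–Tl bond is left at Cα (methoxythallation). The C–Tl bond then ionises with reduction to monovalent thallium while ring B, anti to the metal, bridges to Cα through a phenonium ion and completes the 1,2-shift that forms C3–C1'; the charge ends on Cβ as an oxocarbenium ion that methanol traps, and HC(OMe)3 keeps the medium dry so that the dimethyl acetal 7 results. The closest known reaction type is the Tl(NO3)3-mediated oxidative rearrangement of 2'-hydroxychalcones to 2-aryl-3,3-dimethoxy-1-(2-hydroxyaryl)propan-1-ones and their acid cyclisation to isoflavones. On addition of aqueous HCl the acetal ionises, the 2'-hydroxyl adds to the oxocarbenium carbon in a 6-exo-trig closure that forms O1–C2 and ring C, and the second methanol is eliminated from the 2-methoxyisoflavanone to give the conjugated pyranone. No stereocenter is set, since the C3 center of racemic 7 becomes trigonal in 8. The step needs migration of ring B in preference to migration of the aroyl group and to attack of the 2'-hydroxyl on Cβ (aurone or flavanone formation); the benzyloxy group para to the migrating carbon secures this, and the bromine, meta to that carbon, withdraws only inductively. It also needs the oxidant to spare ring A, which is helped by the electron-withdrawing acyl group and by the hydrogen bond that ties up the only free hydroxyl; benzyl ethers and the C–Br bond are inert to trivalent thallium, whereas an olefinic side chain would not be, which is why C3' carries bromine at this stage.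

**Step 5**
Reactants: 8 5,7-bis(benzyloxy)-3-[4-(benzyloxy)-3-bromophenyl]chromen-4-one; 9 allyltributylstannane
Product: 10 3-[3-allyl-4-(benzyloxy)phenyl]-5,7-bis(benzyloxy)chromen-4-one
Conditions: allylSnBu3 (1.5 equiv), Pd(PPh3)4 (5 mol %), DMF (degassed), 90 °C
Reagents that add atoms: allyltributylstannane, C=CC[Sn](CCCC)(CCCC)CCCC
Why: Stille coupling; zerovalent palladium inserts into the C3'–Br bond, the allyl group is transferred from tin in preference to butyl, and reductive elimination forms C3'–C1''; the chromone and the benzyl ethers are inert under these neutral conditions.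

**Step 6**
Reactants: 10 3-[3-allyl-4-(benzyloxy)phenyl]-5,7-bis(benzyloxy)chromen-4-one
Product: 11 3-(3-allyl-4-hydroxyphenyl)-5,7-dihydroxychromen-4-one
Conditions: BCl3 (1 M in CH2Cl2, 6 equiv), C6HMe5 (9 equiv), CH2Cl2, −78 °C; MeOH quench, aqueous work-up
Reagents that add atoms: none
Why: Lewis-acid cleavage of aryl benzyl ethers; BCl3 coordinates the ether oxygen, the benzyl cation is taken up by pentamethylbenzene (a scavenger that does not bind boron), which should prevent C-benzylation of the electron-rich rings, and at −78 °C the terminal olefin should not be touched.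

**Step 7**
Reactants: 11 3-(3-allyl-4-hydroxyphenyl)-5,7-dihydroxychromen-4-one; 12 methacrolein
Product: 13 (E)-4-[5-(5,7-dihydroxy-4-oxochromen-3-yl)-2-hydroxyphenyl]-2-methylbut-2-enal
Conditions: methacrolein (15 equiv), second-generation Hoveyda–Grubbs catalyst RuCl2(=CH-C6H4-2-OiPr)(H2IMes) (5–10 mol %), 1,4-benzoquinone (10 mol %), CH2Cl2–THF, 40 °C
Reagents that add atoms: methacrolein, C=C(C)C=O
Why: Olefin cross-metathesis of a terminal olefin with a 1,1-disubstituted conjugated aldehyde that does not homodimerise; ethene is lost and the trisubstituted enal should form as the E isomer (formyl trans to the benzylic carbon) under thermodynamic control; benzoquinone intercepts ruthenium hydrides that would move the allyl double bond into conjugation.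

**Step 8**
Reactants: 13 (E)-4-[5-(5,7-dihydroxy-4-oxochromen-3-yl)-2-hydroxyphenyl]-2-methylbut-2-enal
Product: 14 Vogelin E, 5,7-dihydroxy-3-[4-hydroxy-3-[(E)-4-hydroxy-3-methylbut-2-enyl]phenyl]chromen-4-one
Conditions: NaBH4 (2 equiv), CeCl3·7H2O (1.2 equiv), MeOH–THF, −20 °C to 0 °C
Reagents that add atoms: none
Why: Luche reduction; cerium-activated methoxyborohydrides deliver hydride 1,2 to the aldehyde and leave the olefin geometry unchanged, while the chromone carbonyl is a vinylogous ester, hydrogen-bonded to the C5 hydroxyl, and far less electrophilic than the aldehyde.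

## Compound list

1 | 2,4,6-trihydroxyacetophenone | CC(=O)c1c(O)cc(O)cc1O | starting material
2 | benzyl bromide | BrCc1ccccc1 | starting material
3 | 1-[2,4-bis(benzyloxy)-6-hydroxyphenyl]ethanone | CC(=O)c1c(O)cc(OCc2ccccc2)cc1OCc1ccccc1 | intermediate
4 | 3-bromo-4-hydroxybenzaldehyde | O=Cc1ccc(O)c(Br)c1 | starting material
5 | 4-(benzyloxy)-3-bromobenzaldehyde | O=Cc1ccc(OCc2ccccc2)c(Br)c1 | intermediate
6 | (E)-1-[2,4-bis(benzyloxy)-6-hydroxyphenyl]-3-[4-(benzyloxy)-3-bromophenyl]prop-2-en-1-one | O=C(/C=C/c1ccc(OCc2ccccc2)c(Br)c1)c1c(O)cc(OCc2ccccc2)cc1OCc1ccccc1 | intermediate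
7 | 1-[2,4-bis(benzyloxy)-6-hydroxyphenyl]-2-[4-(benzyloxy)-3-bromophenyl]-3,3-dimethoxypropan-1-one (racemic, not isolated) | COC(OC)C(C(=O)c1c(O)cc(OCc2ccccc2)cc1OCc1ccccc1)c1ccc(OCc2ccccc2)c(Br)c1 | intermediate
8 | 5,7-bis(benzyloxy)-3-[4-(benzyloxy)-3-bromophenyl]chromen-4-one | O=c1c(-c2ccc(OCc3ccccc3)c(Br)c2)coc2cc(OCc3ccccc3)cc(OCc3ccccc3)c12 | intermediate
9 | allyltributylstannane | C=CC[Sn](CCCC)(CCCC)CCCC | starting material
10 | 3-[3-allyl-4-(benzyloxy)phenyl]-5,7-bis(benzyloxy)chromen-4-one | C=CCc1cc(-c2coc3cc(OCc4ccccc4)cc(OCc4ccccc4)c3c2=O)ccc1OCc1ccccc1 | intermediate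
11 | 3-(3-allyl-4-hydroxyphenyl)-5,7-dihydroxychromen-4-one | C=CCc1cc(-c2coc3cc(O)cc(O)c3c2=O)ccc1O | intermediate
12 | methacrolein | C=C(C)C=O | starting material
13 | (E)-4-[5-(5,7-dihydroxy-4-oxochromen-3-yl)-2-hydroxyphenyl]-2-methylbut-2-enal | C/C(=C\Cc1cc(-c2coc3cc(O)cc(O)c3c2=O)ccc1O)C=O | intermediate
14 | Vogelin E | C/C(=C\Cc1cc(-c2coc3cc(O)cc(O)c3c2=O)ccc1O)CO | target

## Step count and risks

Total step count: 8. Longest linear sequence: 7 steps (steps 1, 3, 4, 5, 6, 7, 8 from 1; the branch from 4 through step 2 is equally long).

**Step 4 (key step).**
- What may go wrong: oxidation or nitration of the electron-rich ring A by trivalent thallium and the nitric acid it releases; attack of the 2'-hydroxyl on Cβ (aurone or flavanone formation) if the bromine slows the aryl shift more than expected; slow methoxythallation because the tribenzyl chalcone dissolves poorly in methanol.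
- Fallback (sets out from 3, returns at 11): ring C is made first and the C3–C1' bond is formed by cross-coupling instead of migration.
  - 3 is condensed with N,N-dimethylformamide dimethyl acetal (toluene, 90 °C) to the enaminone (E)-1-[2,4-bis(benzyloxy)-6-hydroxyphenyl]-3-(dimethylamino)prop-2-en-1-one F1.
  - Iodine in CHCl3 closes the ring with loss of dimethylamine to 5,7-bis(benzyloxy)-3-iodochromen-4-one F2.
  - Suzuki–Miyaura coupling with 4-(allyloxy)phenylboronic acid (Pd(PPh3)4, K2CO3, DME–H2O, 80 °C) gives 3-[4-(allyloxy)phenyl]-5,7-bis(benzyloxy)chromen-4-one F3.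
  - Aromatic Claisen rearrangement (N,N-diethylaniline, 200 °C) moves the allyl group to C3', the para position being blocked and both ortho positions equivalent, and gives 3-(3-allyl-4-hydroxyphenyl)-5,7-bis(benzyloxy)chromen-4-one F4.
  - The conditions of step 6 then remove the two benzyl ethers and give 11.

**Step 7.**
- What may go wrong: migration of the terminal double bond into conjugation with ring B by ruthenium hydride species, favoured by the neighbouring free phenol; poor solubility of the triphenol; homodimerisation of 11 because the hindered, electron-poor partner reacts slowly.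
- Fallback (sets out from 11, returns at 14): the terminal oxygen is introduced by allylic oxidation instead of being carried by the metathesis partner.
  - 11 is peracetylated (Ac2O, pyridine, DMAP) to 3-(4-acetoxy-3-allylphenyl)-4-oxochromene-5,7-diyl diacetate F5.
  - Cross-metathesis in 2-methyl-2-butene as solvent (second-generation Grubbs catalyst RuCl2(=CHPh)(PCy3)(H2IMes), rt) gives the prenyl compound 3-[4-acetoxy-3-(3-methylbut-2-enyl)phenyl]-4-oxochromene-5,7-diyl diacetate F6.
  - Riley oxidation (catalytic SeO2, t-BuOOH, CH2Cl2, rt) hydroxylates the methyl group trans to the benzylic carbon and gives 3-[4-acetoxy-3-[(E)-4-hydroxy-3-methylbut-2-enyl]phenyl]-4-oxochromene-5,7-diyl diacetate F7. Any enal from over-oxidation is returned to F7 with NaBH4 and CeCl3.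
  - K2CO3 in MeOH removes the three acetates and gives 14.

**Step 5.**
- What may go wrong: slow oxidative addition at the hindered, electron-rich C–Br bond, leading to protodebromination; palladium hydride-mediated migration of the allyl double bond to the propenyl isomer, which would be useless for step 7.
- Fallback (sets out from 8, returns at 10): the polarity of the coupling is reversed.
  - Miyaura borylation of 8 (B2pin2, PdCl2(dppf), KOAc, dioxane, 90 °C) gives 5,7-bis(benzyloxy)-3-[4-(benzyloxy)-3-(4,4,5,5-tetramethyl-1,3,2-dioxaborolan-2-yl)phenyl]chromen-4-one F8.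
  - F8 is coupled with allyl bromide (Pd(PPh3)4, K2CO3, THF–H2O, 60 °C) to give 10.
  - If the C–Br bond itself proves unreactive, the Claisen sequence given for step 4 avoids it altogether.

**Step 6.**
- What may go wrong: C-benzylation of ring A or ring B by benzyl cations that escape the scavenger; addition of HCl to the allyl group or its closure onto the ortho phenol during quench; incomplete cleavage.
- Fallback (sets out from 8, returns at 11): the benzyl ethers are removed before any olefin is present.
  - 8 is treated with BCl3 and C6HMe5 as in step 6 to give 3-(3-bromo-4-hydroxyphenyl)-5,7-dihydroxychromen-4-one F9.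
  - Peracetylation (Ac2O, pyridine, DMAP) gives 3-(4-acetoxy-3-bromophenyl)-4-oxochromene-5,7-diyl diacetate F10.
  - Stille allylation under the conditions of step 5 gives 3-(4-acetoxy-3-allylphenyl)-4-oxochromene-5,7-diyl diacetate F5, the compound already met in the fallback for step 7.
  - K2CO3 in MeOH gives 11.

## Further compounds

F1 | step 4 | (E)-1-[2,4-bis(benzyloxy)-6-hydroxyphenyl]-3-(dimethylamino)prop-2-en-1-one | CN(C)/C=C/C(=O)c1c(O)cc(OCc2ccccc2)cc1OCc1ccccc1
F2 | step 4 | 5,7-bis(benzyloxy)-3-iodochromen-4-one | O=c1c(I)coc2cc(OCc3ccccc3)cc(OCc3ccccc3)c12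
F3 | step 4 | 3-[4-(allyloxy)phenyl]-5,7-bis(benzyloxy)chromen-4-one | C=CCOc1ccc(-c2coc3cc(OCc4ccccc4)cc(OCc4ccccc4)c3c2=O)cc1
F4 | step 4 | 3-(3-allyl-4-hydroxyphenyl)-5,7-bis(benzyloxy)chromen-4-one | C=CCc1cc(-c2coc3cc(OCc4ccccc4)cc(OCc4ccccc4)c3c2=O)ccc1O
F5 | step 7 | 3-(4-acetoxy-3-allylphenyl)-4-oxochromene-5,7-diyl diacetate | C=CCc1cc(-c2coc3cc(OC(C)=O)cc(OC(C)=O)c3c2=O)ccc1OC(C)=O
F6 | step 7 | 3-[4-acetoxy-3-(3-methylbut-2-enyl)phenyl]-4-oxochromene-5,7-diyl diacetate | CC(C)=CCc1cc(-c2coc3cc(OC(C)=O)cc(OC(C)=O)c3c2=O)ccc1OC(C)=O
F7 | step 7 | 3-[4-acetoxy-3-[(E)-4-hydroxy-3-methylbut-2-enyl]phenyl]-4-oxochromene-5,7-diyl diacetate | C/C(=C\Cc1cc(-c2coc3cc(OC(C)=O)cc(OC(C)=O)c3c2=O)ccc1OC(C)=O)CO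
F8 | step 5 | 5,7-bis(benzyloxy)-3-[4-(benzyloxy)-3-(4,4,5,5-tetramethyl-1,3,2-dioxaborolan-2-yl)phenyl]chromen-4-one | CC1(C)OB(c2cc(-c3coc4cc(OCc5ccccc5)cc(OCc5ccccc5)c4c3=O)ccc2OCc2ccccc2)OC1(C)C
F9 | step 6 | 3-(3-bromo-4-hydroxyphenyl)-5,7-dihydroxychromen-4-one | O=c1c(-c2ccc(O)c(Br)c2)coc2cc(O)cc(O)c12
F10 | step 6 | 3-(4-acetoxy-3-bromophenyl)-4-oxochromene-5,7-diyl diacetate | CC(=O)Oc1cc(OC(C)=O)c2c(=O)c(-c3ccc(OC(C)=O)c(Br)c3)coc2c1
A1 | alternative 1 | 5,7-difluoro-3-[4-(triisopropylsilyloxy)-3-[(E)-3-methyl-4-(triisopropylsilyloxy)but-2-enyl]phenyl]chromen-4-one | C/C(=C\Cc1cc(-c2coc3cc(F)cc(F)c3c2=O)ccc1O[Si](C(C)C)(C(C)C)C(C)C)CO[Si](C(C)C)(C(C)C)C(C)C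
A2 | alternative 1 | 2,4,6-trifluorobenzoyl chloride | O=C(Cl)c1c(F)cc(F)cc1F
A3 | alternative 1 | 2-[4-(triisopropylsilyloxy)-3-[(E)-3-methyl-4-(triisopropylsilyloxy)but-2-enyl]phenyl]acetaldehyde | C/C(=C\Cc1cc(CC=O)ccc1O[Si](C(C)C)(C(C)C)C(C)C)CO[Si](C(C)C)(C(C)C)C(C)C
A4 | alternative 2 | 3-[3-[(E)-4-(tert-butyldimethylsilyloxy)-3-methylbut-2-enyl]-4-(methoxymethoxy)phenyl]-5,7-bis(methoxymethoxy)-2-(trimethylsilyl)chromen-4-one | C/C(=C\Cc1cc(-c2c([Si](C)(C)C)oc3cc(OCOC)cc(OCOC)c3c2=O)ccc1OCOC)CO[Si](C)(C)C(C)(C)C
A5 | alternative 2 | 2-hydroxy-4,6-bis(methoxymethoxy)benzaldehyde | O=Cc1c(O)cc(OCOC)cc1OCOC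
A6 | alternative 2 | tert-butyl-[(E)-4-[2-(methoxymethoxy)-5-(trimethylsilylethynyl)phenyl]-2-methylbut-2-enoxy]dimethylsilane | C/C(=C\Cc1cc(C#C[Si](C)(C)C)ccc1OCOC)CO[Si](C)(C)C(C)(C)C
A7 | alternative 3 | 3-[3-[(E)-4-hydroxy-3-methylbut-2-enyl]-4-(methoxymethoxy)phenyl]-5,7-bis(methoxymethoxy)chromen-4-one | C/C(=C\Cc1cc(-c2coc3cc(OCOC)cc(OCOC)c3c2=O)ccc1OCOC)CO
A8 | alternative 3 | propargyl alcohol | C#CCO
A9 | alternative 3 | 3-[3-(chloromethyl)-4-(methoxymethoxy)phenyl]-5,7-bis(methoxymethoxy)chromen-4-one | ClCc1cc(-c2coc3cc(OCOC)cc(OCOC)c3c2=O)ccc1OCOC
A10 | alternative 3 | (E)-[3-(dimethylalumanyloxy)-2-methylprop-1-enyl]dimethylalane | C[Al](C)/C=C(\C)CO[Al](C)C
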